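After 8.00 h the south-west run holds level: up to 30.0 h, the fractions of the charge y_Q (isomer of the product) and y_P (target) move within the scatter.

common to all: gas 17 mM (held)
- south-west: substrate 0.17 M; run made earlier
- flask: substrate 0.34 M; time 4.0 d

south-west run (percent of the substrate charged)

| time / h | isomer of the product / % | target / % |
|---|---|---|
| 2.50 | 46.1 | 14.2 |
| 4.00 | 52.1 | 14.3 |
| 5.00 | 55.3 | 17.9 |
| 8.00 | 57.1 | 17.5 |
| 12.0 | 56.3 | 18.4 |
| 20.0 | 57.6 | 18.7 |
| 30.0 | 57.4 | 17.5 |

(each reading ± 1 percentage point)

- at the start none of the gas is in solution

- ratio of isomer of the product to target at 5.0 min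
- ratio of isomer of the product to target at 4.0 d
- which of isomer of the product and target there is more of at 4.0 d

Turn the question round: for target to lead in the flask at 4.0 d, the ratio y_Q/y_P must fall below 1. Pool the level readings:

R = sum of y_Q / sum of y_P = 3.17

Call this the plateau ratio: isomer over target as read off the level stretch of the south-west run, which I take for the two standing in balance with each other, that is, for thermodynamic control. At the last reading, with the total held, target would have to take 20 percentage points from the isomer to draw level, against a scatter of 1 point. If the balance is one molecule for one, the charge cancels from the ratio, so I commit to 3.17 in the flask at 4.0 d. At 5.0 min I commit to nothing, since the earliest reading is 2.50 h.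

The forecast gives 3.2 (1.8 to 5.5) at 5.0 min and 3.2 (2.5 to 4) at 4.0 d, with isomer of the product ahead: “Both products therefore appear to form in parallel from the start”.

The flask gives 1.61 at 5.0 min and 3.11 at 4.0 d, with isomer of the product ahead, 57.5% against 18.5%.

    substrate + partner → intermediate + released group (k = 0.827 M⁻¹ min⁻¹)
    intermediate ⇌ target (K = 0.771, k = 1.17 min⁻¹)
    intermediate ⇌ isomer of the product (K = 2.40, k = 0.603 min⁻¹)
    gas ⇌ partner, rate k4*(csat - [partner]) (kL = 1.33 min⁻¹)
    2 partner → self-condensation product (k = 16.9 M⁻¹ min⁻¹)

In the flask, the half-life of target for going back through the intermediate, 0.0076 h, is far shorter than 4.0 d. The ratio at 5.0 min, 1.61, lies above the forward ratio 0.515 of the two steps out of the intermediate and below the plateau ratio 3.17 read from the south-west run.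

For the neighbour flask with 0.58 M of substrate, the plateau ratio again says 3.17 at 4.0 d; the computed ratio there is 3.11, with 57.5% of the charge as isomer of the product.

(All runs are calculated with made-up constants; scatter was added.)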